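**Assumption:** the SMILES has no stereocentre and no specified chiral axis, so there is no configuration to set. Any slow rotation about the hindered aryl–indole bond is left uncontrolled.

## Retrosynthetic overview
1. The aryl–indole bonds are not disconnected. Both indoles are opened at N1–C2 and C3–C3a, leading back to 2-iodoaniline (two equivalents) and an unsymmetrical 1,4-diynylbenzene.
2. Key step: a one-pot twofold Larock heteroannulation. The bulky CMe2(vinyl) and SiEt3 alkyne termini each end up at an indole C2, so the reverse prenyl group arrives already in place.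
3. The diyne comes from a 1-bromo-4-iodoarene by Sonogashira coupling at C–I, then alkynylzinc Negishi coupling at C–Br.
4. The bromo-iodoarene comes from 2,4,5-trimethoxyphenol MOM ether by OMOM-directed lithiation/iodination, then NBS. The future free OH is distinct from the three OMe groups from step 1.
5. Ring order: the central benzene is purchased, and both pyrrole rings form together in the penultimate step.

## Route

**Step 1**
Reactants: 1, 2,4,5-trimethoxybenzaldehyde
Product: 2, 2,4,5-trimethoxyphenol
Conditions: mCPBA, CH2Cl2, 0 °C to rt; then K2CO3, MeOH, N2, rt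
Reagents that add atoms: mCPBA, O=C(OO)c1cccc(Cl)c1 (adds one O)
Why: In this Baeyer–Villiger (Dakin-type) oxidation the electron-rich aryl group migrates to give the aryl formate, and methanolysis releases the phenol, which marks the one oxygen that must stay unmethylated.

**Step 2**
Reactants: 2, 2,4,5-trimethoxyphenol
Product: 3, 1,2,4-trimethoxy-5-(methoxymethoxy)benzene
Conditions: MOMCl, i-Pr2NEt, CH2Cl2, 0 °C to rt
Reagents that add atoms: MOMCl, COCCl
Why: Phenol O-alkylation (acetal protection) masks the easily oxidised p-methoxyphenol and installs a stronger metalation director than OMe.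

**Step 3**
Reactants: 3, the MOM ether
Product: 4, 3-iodo-1,2,5-trimethoxy-4-(methoxymethoxy)benzene (iodine between OMOM and OMe)
Conditions: n-BuLi, THF, 0 °C, 1 h; I2, −78 °C to rt
Reagents that add atoms: iodine, II
Why: In this directed ortho-metalation both ring C–H bonds lie between two oxygens, but the chelating OMOM binds n-BuLi better than OMe, so lithiation and iodination occur at the OMOM/OMe-flanked carbon.

**Step 4**
Reactants: 4, the aryl iodide
Product: 5, 1-bromo-4-iodo-2,3,6-trimethoxy-5-(methoxymethoxy)benzene
Conditions: NBS (1.05 equiv), dry MeCN, 0 °C, dark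
Reagents that add atoms: NBS, O=C1CCC(=O)N1Br
Why: Electrophilic aromatic bromination takes the only remaining C–H, which two ortho OMe groups activate, and doing it before any alkyne is present rules out halocyclisation to benzofurans.

**Step 5**
Reactants: 5, the bromo-iodoarene; 6, triethylsilylacetylene
Product: 7, {[4-bromo-2,3,5-trimethoxy-6-(methoxymethoxy)phenyl]ethynyl}triethylsilane
Conditions: PdCl2(PPh3)2 (3 mol %), CuI (6 mol %), Et3N/THF, 40 °C
Reagents that add atoms: 6, triethylsilylacetylene, C#C[Si](CC)(CC)CC
Why: This Sonogashira coupling is chemoselective because oxidative addition into C–I is much faster than into the hindered, electron-rich C–Br at this temperature.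

**Step 6**
Reactants: 8, 2,2-dimethylbut-3-en-1-ol
Product: 9, 2,2-dimethylbut-3-enal (volatile, carried forward as a CH2Cl2 solution)
Conditions: Dess–Martin periodinane, NaHCO3, CH2Cl2, 0 °C to rt
Reagents that add atoms: none
Why: Dess–Martin oxidation of a neopentyl primary alcohol is clean here because the quaternary α-carbon prevents enolisation and alkene migration.

**Step 7**
Reactants: 9, 2,2-dimethylbut-3-enal
Product: 10, 1,1-dibromo-3,3-dimethylpenta-1,4-diene
Conditions: CBr4, PPh3, CH2Cl2, 0 °C
Reagents that add atoms: carbon tetrabromide, BrC(Br)(Br)Br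
Why: The Ramirez/Corey–Fuchs dibromo-olefination works well on non-enolisable, pivaldehyde-type aldehydes and gives an easily handled precursor in place of the volatile enyne.

**Step 8**
Reactants: 10, the dibromodiene (1.5 equiv); 7, the aryl bromide
Product: 11, {[4-(3,3-dimethylpent-4-en-1-yn-1-yl)-2,3,5-trimethoxy-6-(methoxymethoxy)phenyl]ethynyl}triethylsilane
Conditions: 10, n-BuLi (2.05 equiv per 10), THF, −78 to 0 °C; ZnBr2; then 7, Pd2(dba)3/XPhos (5/12 mol %), THF, 60 °C
Reagents that add atoms: 10, C=CC(C)(C)C=C(Br)Br (delivers the C7 enynyl unit)
Why: Corey–Fuchs (Fritsch–Buttenberg–Wiechell) acetylide formation, zinc transmetalation and Negishi alkynylation are used, with the bulky biarylphosphine enabling insertion into the di-ortho-methoxy C–Br bond and all n-BuLi consumed before 7 is added.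

**Step 9 (key step)**
Reactants: 11, the unsymmetrical diyne; 12, 2-iodoaniline (2.5 equiv, added in portions)
Product: 13, 3-{2,3,5-trimethoxy-6-(methoxymethoxy)-4-[2-(2-methylbut-3-en-2-yl)-1H-indol-3-yl]phenyl}-2-(triethylsilyl)-1H-indole (may appear as slowly interconverting rotamers)
Conditions: Pd(OAc)2 (10 mol %), LiCl (2 equiv), Na2CO3 (6 equiv), degassed DMF, 100 °C
Reagents that add atoms: 12, 2-iodoaniline, Nc1ccccc1I (two equivalents, each adding C6H4NH)
Why: In this twofold Larock heteroannulation each syn-carbopalladation puts the aniline aryl on the alkyne carbon bearing the flat central arene and puts Pd next to the tetrahedral SiEt3 or CMe2(vinyl) group, so C–N reductive elimination gives 3-aryl indoles with those groups at C2, and the pendant vinyl cannot intercept the vinyl-Pd because that would need a 3- or 4-membered ring.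

**Step 10**
Reactants: 13, the protected bis-indole
Product: 14, Asterriquinol I, 2-(1H-indol-3-yl)-3,4,6-trimethoxy-5-[2-(2-methylbut-3-en-2-yl)-1H-indol-3-yl]phenol
Conditions: 2 M aq HCl, THF/MeOH (1:1), 40 °C, Ar
Reagents that add atoms: none
Why: Acetal hydrolysis of the MOM ether and ipso-protodesilylation of the 2-silylindole (C2 protonation gives a β-silyl-stabilised cation) occur in one operation, while dilute acid leaves the monosubstituted alkene, the aryl methyl ethers and the C2 tert-alkyl group intact.

## Compound list
1 | 2,4,5-trimethoxybenzaldehyde | COc1cc(OC)c(C=O)cc1OC | starting material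
2 | 2,4,5-trimethoxyphenol | COc1cc(OC)c(O)cc1OC | intermediate
3 | 1,2,4-trimethoxy-5-(methoxymethoxy)benzene | COCOc1cc(OC)c(OC)cc1OC | intermediate
4 | 3-iodo-1,2,5-trimethoxy-4-(methoxymethoxy)benzene | COCOc1c(I)c(OC)c(OC)cc1OC | intermediate
5 | 1-bromo-4-iodo-2,3,6-trimethoxy-5-(methoxymethoxy)benzene | COCOc1c(I)c(OC)c(OC)c(Br)c1OC | intermediate
6 | triethylsilylacetylene | C#C[Si](CC)(CC)CC | starting material
7 | {[4-bromo-2,3,5-trimethoxy-6-(methoxymethoxy)phenyl]ethynyl}triethylsilane | COCOc1c(C#C[Si](CC)(CC)CC)c(OC)c(OC)c(Br)c1OC | intermediate
8 | 2,2-dimethylbut-3-en-1-ol | C=CC(C)(C)CO | starting material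
9 | 2,2-dimethylbut-3-enal | C=CC(C)(C)C=O | intermediate
10 | 1,1-dibromo-3,3-dimethylpenta-1,4-diene | C=CC(C)(C)C=C(Br)Br | intermediate
11 | {[4-(3,3-dimethylpent-4-en-1-yn-1-yl)-2,3,5-trimethoxy-6-(methoxymethoxy)phenyl]ethynyl}triethylsilane | COCOc1c(C#C[Si](CC)(CC)CC)c(OC)c(OC)c(C#CC(C)(C)C=C)c1OC | intermediate
12 | 2-iodoaniline | Nc1ccccc1I | starting material
13 | MOM/2-TES-protected bis-indole | COCOc1c(-c2c([Si](CC)(CC)CC)[nH]c3ccccc23)c(OC)c(OC)c(-c2c(C(C)(C)C=C)[nH]c3ccccc23)c1OC | intermediate
14 | Asterriquinol I | C=CC(C)(C)c1[nH]c2ccccc2c1-c1c(OC)c(O)c(-c2c[nH]c3ccccc23)c(OC)c1OC | target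

## Summary
Total steps: 10.
Longest linear sequence: 8 (steps 1–5, then 8–10). Steps 6–7 are a two-step side branch.

**Steps most likely to fail, with fallbacks**

1. **Step 9, twofold Larock.**
   - Risks: insertion into the doubly hindered aryl/tert-alkyl alkyne may be slow or mis-oriented, and excess aryl-Pd may undergo Heck arylation of the vinyl group.
   - Fallback: install the reverse prenyl group after indole formation.
     - Couple 7 with trimethylsilylacetylene instead of the enyne, and run the twofold Larock on the TMS/TES diyne, where both insertions are silyl-directed.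
     - Remove the more labile 2-TMS group selectively.
     - Reverse-prenylate the freed C2 through the 3-chloroindolenine (t-BuOCl) and prenyl-9-BBN, with TES blocking C2 of the other indole.
     - Finish with step 10.
2. **Step 3, site selectivity of the metalation.**
   - Risk: lithiation at the OMe/OMe-flanked C–H may compete with the OMOM/OMe-flanked one.
   - Fallback: start from symmetrical 1,2,4,5-tetramethoxybenzene, where lithiation has no regiochemical issue.
     - Lithiate and quench with DMF to give 2,3,5,6-tetramethoxybenzaldehyde.
     - Apply BCl3 chelation-controlled demethylation ortho to the aldehyde, which fixes the OH next to the future unsubstituted indole.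
     - Protect as the MOM ether, then use Corey–Fuchs homologation with a TESCl quench to make the silylalkyne.
     - Brominate the last C–H with NBS at the aldehyde stage, before the alkyne exists, to rejoin the route at 7.
3. **Step 8, alkynylation of the di-ortho-methoxy, electron-rich aryl bromide.**
   - Risk: oxidative addition into this C–Br bond may be too slow.
   - Fallback: reverse the polarity and drop palladium. Carry out Br/Li exchange on 7 at −78 °C, then treat the aryllithium with the p-tolylsulfonyl alkyne made from 10 (TolSO2–C≡C–CMe2CH=CH2). Addition–elimination at the sulfonyl-bearing carbon gives 11.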